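The readings were generated by integration with made-up constants, and the scatter is random.

If reagent is fed into a stirred substrate, the substrate answers to the reagent concentration summed over time, so I replaced that rising curve by its mean.

| setting | larch | alder | oak | flask |
|---|---|---|---|---|
| substrate | 0.12 M | 0.19 M | 0.25 M | 0.25 M |
| reagent | 0.225 M (fed, over 30 min) | 0.225 M (fed, over 30 min) | 0.34 M (fed, over 30 min) | 0.225 M (fed, over 30 min) |
| remark | run made earlier; the fed solution adds 0.25 times the starting volume | run made earlier; the fed solution adds 0.25 times the starting volume | run made earlier; the fed solution adds 0.25 times the starting volume | the fed solution adds 0.25 times the starting volume |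
| time |  |  |  | 30 min |

| run | time / min | substrate / % | double product / % |
|---|---|---|---|
| larch | 1.33 | 99.6 | 0.4 |
| larch | 4.00 | 98.2 | 0 |
| larch | 6.00 | 96.0 | 0.1 |
| larch | 10.0 | 90.0 | 1.1 |
| larch | 15.0 | 79.5 | 1.0 |
| larch | 20.0 | 70.1 | 2.5 |
| alder | 1.33 | 99.2 | 0 |
| alder | 2.50 | 99.3 | 0.6 |
| alder | 4.00 | 98.6 | 0 |
| alder | 6.00 | 96.4 | 0 |
| alder | 10.0 | 90.6 | 0 |
| alder | 20.0 | 70.8 | 2.4 |
| oak | 1.50 | 99.3 | 0.3 |
| oak | 5.00 | 95.7 | 0.4 |
| oak | 8.00 | 90.6 | 0 |
| oak | 12.0 | 82.4 | 0.7 |
| oak | 20.0 | 62.4 | 3.1 |

(scatter of a reading: 0.5 percentage points)

- every charge counts on the volume at the start, and the solution that is fed holds the whole dose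

* amount of substrate in the flask at 30 min, in percent of the substrate charged
* amount of double product in the flask at 30 min, in percent of the substrate charged
* amount of mono adduct in the flask at 30 min, in percent of the substrate charged
* concentration of reagent at 30 min, in M

Larch and alder kept nearly equal percentages at 20.0 min, 70.1% and 70.8%, from different charges. So I took substrate loss as first order in substrate, which makes it pseudo-first-order at a fixed reagent level. Undisturbed reagent rises nearly straight, so its mean is 0.5 of its end value. The reagent spent grows about as time squared, so its mean is the end value over 3. Each mono adduct costs one reagent and each double product two.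

Larch, mean reagent to 20.0 min: 0.0532 M

Rate constant read from larch: 0.00557 M⁻¹ s⁻¹

Second step over first, read from oak's noisy double product, which grows as this ratio times half the squared lost share: 0.439

For the flask I guessed 0.5 of the substrate lost, and the substrate left came back as 58.8%. Feeding that in returned 54.8%, so I took the midpoint:

Substrate left: 56.8%

Mean reagent concentration over the feed, c_mean: 0.0585 M

Growing volume bends the rise, lifting the undisturbed mean by 7.43% in the flask and by 5.13% in larch, and my constant already carries the larch error.

The ladder in the flask starts with the feed, 30 min. Substrate's time constant at c_mean is longer, 51.2 min, and mono adduct's is longer still, 117 min. So I expected 4.09% double product, 39.1% mono adduct and 0.0854 M reagent.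

The forecast said 56.8% substrate, 5% double product, 38.2% mono adduct and 0.084 M reagent, noting “Double product is near the noise level”.

The flask gave 56.5%, 3.91%, 39.1% and 0.0833 M.

    substrate + reagent → mono adduct + by-product (k = 0.00580 M⁻¹ s⁻¹)
    reagent + mono adduct → double product + by-product (k = 0.00200 M⁻¹ s⁻¹)
    reagent + tris adduct → tetra adduct + by-product (k = 0.00340 M⁻¹ s⁻¹)
    reagent + double product → tris adduct + by-product (k = 0.00330 M⁻¹ s⁻¹)

Read back through my constant, the flask's substrate stood for a mean of 0.0569 M, against my 0.0585 M. A neighbouring flask took 0.38 M of reagent, its other charges unchanged. The same two passes gave 31.6% and 36.9%, so 34.2% substrate, a mean of 0.102 M and 9.48% double product. That neighbouring flask held 36.9% substrate and 9.14% double product.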